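## Retrosynthetic overview

1. Ester C(acyl)–O bond: target 14 ⇒ acid 10 (used as its acid chloride 12) + (R)-terpinen-4-ol 11, which brings the only stereocentre.
2. Acid 10 ⇒ phenol ester 8 by O-methylation and saponification.
3. Both aryl–CH2(prenyl) bonds ⇒ two aromatic Claisen rearrangements of 1,1-dimethylallyl aryl ethers (6 ⇒ 8 and 3 ⇒ 5); the allylic transposition turns the tertiary ether into the linear prenyl group.
4. Ethers 3 and 6 ⇒ phenols 1 and 5 + tertiary allylic carbonate 2 (Pd-catalysed O-allylation).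
5. No ring is constructed: the benzene ring comes from 1 and the cyclohexene ring from 11.

Assumption: (R)-(−)-terpinen-4-ol 11 (≥98% ee, checked by chiral GC before use) and carbonate 2 are taken as purchasable.

## Route

Step 1
Reactants: 1 methyl 4-hydroxybenzoate; 2 tert-butyl 2-methylbut-3-en-2-yl carbonate
Product: 3 methyl 4-[(2-methylbut-3-en-2-yl)oxy]benzoate
Conditions: 2 (1.5 equiv), Pd(PPh3)4 (2 mol%), 4 Å MS, THF, 0 °C
Reagents that add atoms: none
Why: Decarboxylative Tsuji–Trost O-allylation: Pd(0) ionises 2 to a 1,1-dimethyl-π-allyl complex, CO2 and tert-butoxide, which deprotonates the phenol, and the phenoxide attacks the more substituted allyl terminus under kinetic control at 0 °C to give the tertiary ether (no stereocentre formed).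

Step 2
Reactants: 3 methyl 4-[(2-methylbut-3-en-2-yl)oxy]benzoate
Product: 5 methyl 4-hydroxy-3-(3-methylbut-2-en-1-yl)benzoate, via Claisen dienone 4 (not isolated)
Conditions: PhNEt2, 150 °C, Ar
Reagents that add atoms: none
Why: Aromatic Claisen rearrangement, a [3,3]-sigmatropic shift through a chair transition state that forms the aryl–CH2 bond at the ortho carbon with allylic transposition (tertiary ether in, linear prenyl out), followed by tautomerisation of dienone 4, whose transient stereocentre is lost on aromatisation; the basic solvent suppresses acid-catalysed chroman formation.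

Step 3
Reactants: 5 methyl 4-hydroxy-3-(3-methylbut-2-en-1-yl)benzoate; 2 tert-butyl 2-methylbut-3-en-2-yl carbonate
Product: 6 methyl 3-(3-methylbut-2-en-1-yl)-4-[(2-methylbut-3-en-2-yl)oxy]benzoate
Conditions: 2 (2 equiv), Pd(PPh3)4 (3 mol%), 4 Å MS, THF, 0–5 °C
Reagents that add atoms: none
Why: The same Pd-catalysed decarboxylative O-allylation (Tsuji–Trost type); the trisubstituted prenyl olefin is inert to Pd(0) and a single ortho substituent still allows the phenoxide to attack the tertiary terminus at low temperature.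

Step 4
Reactants: 6 methyl 3-(3-methylbut-2-en-1-yl)-4-[(2-methylbut-3-en-2-yl)oxy]benzoate
Product: 8 methyl 4-hydroxy-3,5-bis(3-methylbut-2-en-1-yl)benzoate, via Claisen dienone 7 (not isolated)
Conditions: PhNEt2, 150 °C, Ar
Reagents that add atoms: none
Why: Second aromatic Claisen rearrangement ([3,3]-sigmatropic): only the unsubstituted ortho carbon can rearomatise by tautomerisation of dienone 7, migration to the prenylated ortho carbon is reversible and the para position is blocked by the ester, so the second aryl–prenyl bond forms selectively.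

Step 5
Reactants: 8 methyl 4-hydroxy-3,5-bis(3-methylbut-2-en-1-yl)benzoate
Product: 10 4-methoxy-3,5-bis(3-methylbut-2-en-1-yl)benzoic acid, via methyl ester 9 (not isolated)
Conditions: MeI, K2CO3, acetone, reflux; filter, concentrate; LiOH, THF/MeOH/H2O, 50 °C; then cold 1 M HCl to pH 3
Reagents that add atoms: iodomethane, CI; lithium hydroxide (supplies the carboxyl OH oxygen), [Li+].[OH-]
Why: Williamson O-methylation of the hindered phenoxide followed, after removal of excess MeI, by BAc2 saponification of the methyl ester; the prenyl olefins are inert to base and to the brief cold acidification.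

Step 6
Reactants: 10 4-methoxy-3,5-bis(3-methylbut-2-en-1-yl)benzoic acid; 11 (R)-(−)-terpinen-4-ol [(1R)-4-methyl-1-(propan-2-yl)cyclohex-3-en-1-ol]
Product: 14 (1R)-4-methyl-1-(propan-2-yl)cyclohex-3-en-1-yl 4-methoxy-3,5-bis(3-methylbut-2-en-1-yl)benzoate, via acid chloride 12 (not isolated), via lithium alkoxide 13 (not isolated)
Conditions: 10, Ghosez's reagent (1-chloro-N,N,2-trimethylprop-1-en-1-amine, 1.05 equiv), CH2Cl2, 0 °C→rt; separately 11 (1.2 equiv), n-BuLi (1.15 equiv), THF, −78→0 °C; combine at 0 °C→rt; sat. NaHCO3 work-up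
Reagents that add atoms: none
Why: Nucleophilic acyl substitution in which Ghosez's reagent makes the acid chloride without free HCl (so the prenyl olefins are not hydrochlorinated) and the pre-formed lithium alkoxide acylates the hindered tertiary oxygen; the C–O bond at the stereocentre is never broken, so the (R) configuration bought in 11 is carried unchanged into 14.

## Compound list

1 | methyl 4-hydroxybenzoate | COC(=O)c1ccc(O)cc1 | starting material
2 | tert-butyl 2-methylbut-3-en-2-yl carbonate | C=CC(C)(C)OC(=O)OC(C)(C)C | starting material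
3 | methyl 4-[(2-methylbut-3-en-2-yl)oxy]benzoate | COC(=O)c1ccc(OC(C)(C)C=C)cc1 | intermediate
4 | methyl 3-(3-methylbut-2-en-1-yl)-4-oxocyclohexa-1,5-diene-1-carboxylate (Claisen dienone, racemic, transient) | COC(=O)C1=CC(CC=C(C)C)C(=O)C=C1 | intermediate
5 | methyl 4-hydroxy-3-(3-methylbut-2-en-1-yl)benzoate | COC(=O)c1ccc(O)c(CC=C(C)C)c1 | intermediate
6 | methyl 3-(3-methylbut-2-en-1-yl)-4-[(2-methylbut-3-en-2-yl)oxy]benzoate | COC(=O)c1ccc(OC(C)(C)C=C)c(CC=C(C)C)c1 | intermediate
7 | methyl 3,5-bis(3-methylbut-2-en-1-yl)-4-oxocyclohexa-1,5-diene-1-carboxylate (Claisen dienone, racemic, transient) | COC(=O)C1=CC(CC=C(C)C)C(=O)C(CC=C(C)C)=C1 | intermediate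
8 | methyl 4-hydroxy-3,5-bis(3-methylbut-2-en-1-yl)benzoate | COC(=O)c1cc(CC=C(C)C)c(O)c(CC=C(C)C)c1 | intermediate
9 | methyl 4-methoxy-3,5-bis(3-methylbut-2-en-1-yl)benzoate | COC(=O)c1cc(CC=C(C)C)c(OC)c(CC=C(C)C)c1 | intermediate
10 | 4-methoxy-3,5-bis(3-methylbut-2-en-1-yl)benzoic acid | COc1c(CC=C(C)C)cc(C(=O)O)cc1CC=C(C)C | intermediate
11 | (R)-(−)-terpinen-4-ol, (1R)-4-methyl-1-(propan-2-yl)cyclohex-3-en-1-ol | O[C@@]1(C(C)C)CC=C(C)CC1 | starting material
12 | 4-methoxy-3,5-bis(3-methylbut-2-en-1-yl)benzoyl chloride | COc1c(CC=C(C)C)cc(C(=O)Cl)cc1CC=C(C)C | intermediate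
13 | lithium (1R)-4-methyl-1-(propan-2-yl)cyclohex-3-en-1-olate | [Li+].[O-][C@@]1(C(C)C)CC=C(C)CC1 | intermediate
14 | (1R)-4-methyl-1-(propan-2-yl)cyclohex-3-en-1-yl 4-methoxy-3,5-bis(3-methylbut-2-en-1-yl)benzoate | COc1c(CC=C(C)C)cc(C(=O)O[C@@]2(C(C)C)CC=C(C)CC2)cc1CC=C(C)C | target

## Summary and risks

Total step count: 6. Longest linear sequence: 6 (1 → 3 → 5 → 6 → 8 → 10 → 14).

The three steps most likely to fail:

Step 3. With the ortho-substituted, electron-poor phenol 5 the Pd reaction can drift to the thermodynamic linear prenyl ether, which would give the wrong (reverse-prenyl) Claisen product. The fallback sets out from 5. Copper-catalysed O-alkylation with 3-chloro-3-methylbut-1-yne (DBU, cat. CuCl2, MeCN, 0 °C) gives the propargylic ether methyl 3-(3-methylbut-2-en-1-yl)-4-[(2-methylbut-3-yn-2-yl)oxy]benzoate F1. Semi-hydrogenation of the alkyne (H2, Lindlar catalyst, quinoline, EtOAc) then comes back to the route at 6.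

Step 4. The tertiary allyl ether of the electron-poor phenol may fragment to 5 and isoprene instead of rearranging. The fallback sets out from 5 and uses a simple allyl ether, which cannot ionise. Allyl bromide and K2CO3 in acetone give methyl 3-(3-methylbut-2-en-1-yl)-4-(prop-2-en-1-yloxy)benzoate F2. Its Claisen rearrangement (PhNEt2, 190 °C) passes through the dienone methyl 5-(3-methylbut-2-en-1-yl)-4-oxo-3-(prop-2-en-1-yl)cyclohexa-1,5-diene-1-carboxylate F3 to methyl 4-hydroxy-3-(3-methylbut-2-en-1-yl)-5-(prop-2-en-1-yl)benzoate F4. Olefin cross-metathesis with 2-methylbut-2-ene (Grubbs II, CH2Cl2, 40 °C) converts the allyl into the prenyl group and comes back to the route at 8.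

Step 6. The tertiary alkoxide is very hindered, and the acid chloride of a bis-prenyl arene is sensitive to traces of HCl and moisture. The fallback sets out from 10. CDI in THF at rt gives the isolable, HCl-free acyl imidazole (1H-imidazol-1-yl)[4-methoxy-3,5-bis(3-methylbut-2-en-1-yl)phenyl]methanone F5. This is treated with alkoxide 13 (from 11 and n-BuLi, THF, 0 °C→rt, NH4Cl work-up) and comes back to the route at 14.

## Further compounds

F1 | step 3 | methyl 3-(3-methylbut-2-en-1-yl)-4-[(2-methylbut-3-yn-2-yl)oxy]benzoate | COC(=O)c1ccc(OC(C)(C)C#C)c(CC=C(C)C)c1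
F2 | step 4 | methyl 3-(3-methylbut-2-en-1-yl)-4-(prop-2-en-1-yloxy)benzoate | COC(=O)c1ccc(OCC=C)c(CC=C(C)C)c1
F3 | step 4 | methyl 5-(3-methylbut-2-en-1-yl)-4-oxo-3-(prop-2-en-1-yl)cyclohexa-1,5-diene-1-carboxylate (racemic, transient) | COC(=O)C1=CC(CC=C)C(=O)C(CC=C(C)C)=C1
F4 | step 4 | methyl 4-hydroxy-3-(3-methylbut-2-en-1-yl)-5-(prop-2-en-1-yl)benzoate | COC(=O)c1cc(CC=C)c(O)c(CC=C(C)C)c1
F5 | step 6 | (1H-imidazol-1-yl)[4-methoxy-3,5-bis(3-methylbut-2-en-1-yl)phenyl]methanone | COc1c(CC=C(C)C)cc(C(=O)n2ccnc2)cc1CC=C(C)C
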